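All constants are invented.

The trap I watched for in this flask was reading the target as an end product, when the step that makes it also runs backwards and hands starting material to the side reaction.

    gas phase ⇌ dissolved gas, rate k1*(csat - [dissolved gas]) (k1 = 0.63 s⁻¹, csat = 82 mM)
    starting material + dissolved gas ⇌ target (K2 = 7.1 L mol⁻¹, k2 = 0.56 L mol⁻¹ s⁻¹)
    starting material → side product (k3 = 0.072 s⁻¹)
    starting material + target ⇌ idle adduct, settled at all times (K4 = 1.3 L mol⁻¹)

in all of them: gas phase 82 mM (held); time 20 s
- Sunday's: starting material 0.080 M
- Thursday's: starting material 0.20 M
- Saturday's: starting material 0.60 M
- Tuesday's: starting material 2.0 M

- percent here means starting material units held: one idle adduct counts as two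
- what is said of target includes idle adduct
- at the start none of the gas is dissolved
- in an amount of target, one idle adduct counts as one target
- "hardly changes" means that all values lie within two and a half points (for a concentration: within two and a half percent of the largest)
- run time (Sunday's): 20 s

1. amount of target at the end, in percent of the starting material charged for Sunday's, Thursday's, Saturday's, Tuesday's, in this order
2. the shape of the row from first to last (rises all the way / hardly changes / falls, then rises / falls all the way / rises, then falls)

I ran the flask slowly in my head, following one molecule of starting material. In the first instants on Sunday's flask the gas crossing had a half-time of 1.10 s, shorter than the 9.6 s half-life of starting material by the side step alone, so there I held the dissolved gas at saturation, which makes the step to target pseudo-first-order in starting material. At the full charge, uptake per unit of dissolved gas was 0.336 s⁻¹ on Saturday's flask, less than the transfer coefficient 0.63 s⁻¹. At the full charge on Tuesday's flask it was 1.12 s⁻¹, more than that, so I expected the gas there to sag early.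

In the middle the molecule stood at a fork: towards target at 0.0459 s⁻¹, towards side product at 0.072 s⁻¹. Each visit to the fork therefore sent it to target with a chance of 38.9%, and from target it came back at 0.0789 s⁻¹. With the gas held at saturation and the idle adduct set aside, the charge enters none of these rates.

Towards the end, solving the linked pair gave a slow rate of 0.0351 s⁻¹ and a quick one of 0.162 s⁻¹. That gave 16.5% as the target chance, the chance that one charged molecule stands as target at the end with the gas held at saturation from the first instant. I left the idle adduct out. Its constant times the starting concentration is 0.10 on Sunday's flask but larger on Tuesday's, at 2.60, so my flat row was weakest there.

The forecast gave 16.6%, 16.9%, 17.7% and 18.6%, called hardly changes, on the ground that “more starting material starves the dissolved gas, but this is offset by the adduct”. Its row rose by 2 percentage points where mine stayed flat.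

The flask gave 15.4%, 15.5%, 15.4% and 14.0%, a row that hardly changes, and on Sunday's flask the relaxation half-life by the step to target alone, both ways together, was 5.19 s at the end, short against the 20 s run, while the amount of target reached 0.933 of the target chance. Tuesday's flask reached 0.848 of that same chance, with dissolved gas at 0.0546 M after 10.0 s, where Sunday's flask held 0.0807 M.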